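**Strategy.** Everything rests on cutting both C–Br bonds at C3 and C4 of ring A (the phenol ring; C1 OH, C2 O-aryl, C5 H, C6 Br) back to a C3–C4 aryne. The key step exploits that these two bromines are vicinal and sit directly beside the C2 aryloxy oxygen: one fluoride-triggered operation adds bromide at C4 and Br+ at C3, so the bromine meta to the future OH needs no electrophilic substitution. The precursor is an ortho-silyl aryl triflate carrying the C1 oxygen as a methyl ether and the C2 phenoxy group already in place; the remaining three bromines (C6, C2', C4') follow the natural ortho/para direction of the oxygens.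

Key step: step 6

Remark: ring A is numbered as in the target throughout the text (C1 bears the oxygen that ends as OH, C2 the aryloxy oxygen, C3 and C4 are the aryne carbons, then C5 and C6); ring B positions are primed. Compound names use systematic locants, which can differ. The target has no stereocentre, so no configuration has to be set. The structures of the key-step precursor and product were checked against the target and found consistent; no correction was needed.

**Step 1**
Reactants: 1 2,6-dimethoxyphenol; 2 diphenyliodonium trifluoromethanesulfonate
Product: 3 1,3-dimethoxy-2-phenoxybenzene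
Conditions: t-BuOK, THF, 0 °C → 40 °C
Reagents that add atoms: diphenyliodonium trifluoromethanesulfonate (2), [O-]S(=O)(=O)C(F)(F)F.c1ccc(cc1)[I+]c1ccccc1
Why: Ligand coupling of the potassium phenoxide with the diaryliodonium salt (metal-free O-arylation) tolerates the two ortho methoxy groups, and a symmetric salt can only transfer phenyl.

**Step 2**
Reactants: 3 1,3-dimethoxy-2-phenoxybenzene
Product: 4 3-methoxy-2-phenoxyphenol
Conditions: NaSEt, DMF, 130 °C; aq. HCl
Reagents that add atoms: none
Why: Thiolate SN2 O-demethylation of an aryl methyl ether should stop after one cleavage because the phenoxide formed shuts down attack on the second methoxy group, and the two methoxy groups of 3 are equivalent so no regiochemical issue arises.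

**Step 3**
Reactants: 4 3-methoxy-2-phenoxyphenol; 5 isopropyl isocyanate
Product: 6 3-methoxy-2-phenoxyphenyl N-(propan-2-yl)carbamate
Conditions: Et3N (cat.), CH2Cl2, rt
Reagents that add atoms: isopropyl isocyanate (5), CC(C)N=C=O
Why: Amine-catalysed addition of the phenol to the isocyanate (carbamoylation) installs the N-monoalkyl carbamate that serves as a removable directing group.

**Step 4**
Reactants: 6 3-methoxy-2-phenoxyphenyl N-(propan-2-yl)carbamate; 7 chlorotrimethylsilane
Product: 11 3-methoxy-2-phenoxy-6-(trimethylsilyl)phenyl N-(propan-2-yl)carbamate, via N-TBS carbamate 8 (not isolated), via ortho-lithiated N-TBS carbamate 9 (not isolated), via N-TBS C-TMS carbamate 10 (not isolated)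
Conditions: TBSOTf, TMEDA, Et2O, 0 °C → rt; n-BuLi, TMEDA, −78 °C; TMSCl, −78 °C → rt; aq. NaHSO4
Reagents that add atoms: chlorotrimethylsilane (7), C[Si](C)(C)Cl
Why: Directed ortho-metalation: after in situ N-silylation the O-aryl carbamate is the strongest director on ring A and its only free ortho position is the future C4 (the other ortho carbon carries the phenoxy group), so lithiation and silyl quench place silicon there, and the N-silyl group is lost on acidic work-up.

**Step 5**
Reactants: 11 3-methoxy-2-phenoxy-6-(trimethylsilyl)phenyl N-(propan-2-yl)carbamate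
Product: 13 3-methoxy-2-phenoxy-6-(trimethylsilyl)phenyl trifluoromethanesulfonate, via silylphenol 12 (not isolated)
Conditions: DBU, Et2NH, MeCN, 40 °C; then PhNTf2, rt
Reagents that add atoms: N-phenylbis(trifluoromethanesulfonimide), O=S(=O)(N(c1ccccc1)S(=O)(=O)C(F)(F)F)C(F)(F)F
Why: DBU-induced E1cB loss of isopropyl isocyanate (scavenged by Et2NH as a urea) frees the phenoxide, which is triflated in the same flask so that the protodesilylation-prone ortho-silylphenol is never isolated.

**Step 6**
Reactants: 13 3-methoxy-2-phenoxy-6-(trimethylsilyl)phenyl trifluoromethanesulfonate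
Product: 16 1,2-dibromo-4-methoxy-3-phenoxybenzene, via aryne 14 (not isolated), via 2-bromoaryl anion 15 (not isolated)
Conditions: CsF, n-Bu4NBr, CBr4, MeCN, 0 °C → rt; aq. NH4Cl
Reagents that add atoms: tetrabutylammonium bromide, CCCC[N+](CCCC)(CCCC)CCCC.[Br-]; carbon tetrabromide, BrC(Br)(Br)Br
Why: Fluoride attacks silicon of 13, the aryl anion expels triflate and the C3–C4 aryne 14 forms; bromide adds at C4, the aryne carbon remote from the C2 aryloxy group, because the resulting C3 anion 15 is stabilised inductively by the adjacent oxygen, and 15 then abstracts Br+ from CBr4 (halophilic substitution) to finish the sequence. The closest known reaction type is the 1,2-dihalogenation of arynes released from 2-(trimethylsilyl)aryl triflates, combined with the trapping of aryne-derived aryl anions by polyhalomethanes. No ring is closed and no stereocentre is created. The step needs bromide to outrun fluoride as the nucleophile (soluble n-Bu4NBr in excess against sparingly soluble CsF) and bromine transfer to outrun protonation of 15 by the medium (CBr4 in excess, dry MeCN). The sense of addition is irrelevant because both new substituents are bromine, and a bromine donor that liberates no free Br2 is chosen so that the aryl–silicon bond of unreacted 13 is not cut by ipso-bromodesilylation.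

**Step 7**
Reactants: 16 1,2-dibromo-4-methoxy-3-phenoxybenzene
Product: 17 3,4-dibromo-2-phenoxyphenol
Conditions: BBr3, CH2Cl2, −78 °C → rt; H2O
Reagents that add atoms: none
Why: Lewis-acid O-demethylation with BBr3 cleaves only the alkyl–oxygen bond, leaving the diaryl ether and both aryl bromides untouched.

**Step 8**
Reactants: 17 3,4-dibromo-2-phenoxyphenol
Product: 18 3,4,6-tribromo-2-(2,4-dibromophenoxy)phenol
Conditions: Br2 (3.1 equiv), AcOH, rt → 60 °C; aq. NaHSO3
Reagents that add atoms: bromine, BrBr
Why: Electrophilic aromatic bromination follows the oxygen directors: the free OH sends bromine to C6, its only open ortho/para site, the ether oxygen sends two bromines to C4' and then C2' of ring B, while C5 should stay free because it is meta to OH, flanked by C4–Br and C6–Br, and para to an ether oxygen that its two ortho neighbours twist out of conjugation with ring A.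

**Compound list**
1 | 2,6-dimethoxyphenol | COc1cccc(OC)c1O | starting material
2 | diphenyliodonium trifluoromethanesulfonate | [O-]S(=O)(=O)C(F)(F)F.c1ccc(cc1)[I+]c1ccccc1 | starting material
3 | 1,3-dimethoxy-2-phenoxybenzene | COc1cccc(OC)c1Oc1ccccc1 | intermediate
4 | 3-methoxy-2-phenoxyphenol | COc1cccc(O)c1Oc1ccccc1 | intermediate
5 | isopropyl isocyanate | CC(C)N=C=O | starting material
6 | 3-methoxy-2-phenoxyphenyl N-(propan-2-yl)carbamate | COc1cccc(OC(=O)NC(C)C)c1Oc1ccccc1 | intermediate
7 | chlorotrimethylsilane | C[Si](C)(C)Cl | starting material
8 | 3-methoxy-2-phenoxyphenyl N-(tert-butyldimethylsilyl)-N-(propan-2-yl)carbamate (formed in the flask in step 4) | COc1cccc(OC(=O)N(C(C)C)[Si](C)(C)C(C)(C)C)c1Oc1ccccc1 | intermediate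
9 | [2-{[(tert-butyldimethylsilyl)(propan-2-yl)carbamoyl]oxy}-4-methoxy-3-phenoxyphenyl]lithium (formed in the flask in step 4) | COc1ccc([Li])c(OC(=O)N(C(C)C)[Si](C)(C)C(C)(C)C)c1Oc1ccccc1 | intermediate
10 | 3-methoxy-2-phenoxy-6-(trimethylsilyl)phenyl N-(tert-butyldimethylsilyl)-N-(propan-2-yl)carbamate (formed in the flask in step 4) | COc1ccc([Si](C)(C)C)c(OC(=O)N(C(C)C)[Si](C)(C)C(C)(C)C)c1Oc1ccccc1 | intermediate
11 | 3-methoxy-2-phenoxy-6-(trimethylsilyl)phenyl N-(propan-2-yl)carbamate | COc1ccc([Si](C)(C)C)c(OC(=O)NC(C)C)c1Oc1ccccc1 | intermediate
12 | 3-methoxy-2-phenoxy-6-(trimethylsilyl)phenol (formed in the flask in step 5, present as its DBU salt) | COc1ccc([Si](C)(C)C)c(O)c1Oc1ccccc1 | intermediate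
13 | 3-methoxy-2-phenoxy-6-(trimethylsilyl)phenyl trifluoromethanesulfonate | COc1ccc([Si](C)(C)C)c(OS(=O)(=O)C(F)(F)F)c1Oc1ccccc1 | intermediate
14 | 4-methoxy-3-phenoxybenzyne (1,2-didehydro-4-methoxy-3-phenoxybenzene; formed in the flask in step 6) | COC1=C(Oc2ccccc2)C#CC=C1 | intermediate
15 | 6-bromo-3-methoxy-2-phenoxyphenyl anion, drawn as its caesium salt (formed in the flask in step 6) | [Cs+].COc1ccc(Br)[c-]c1Oc1ccccc1 | intermediate
16 | 1,2-dibromo-4-methoxy-3-phenoxybenzene | COc1ccc(Br)c(Br)c1Oc1ccccc1 | intermediate
17 | 3,4-dibromo-2-phenoxyphenol | Oc1ccc(Br)c(Br)c1Oc1ccccc1 | intermediate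
18 | 3,4,6-tribromo-2-(2,4-dibromophenoxy)phenol (CNP0266876.0) | Oc1c(Br)cc(Br)c(Br)c1Oc1ccc(Br)cc1Br | target

**Step count.** Total: 8 steps. Longest linear sequence: 8 steps (from 1).

**Steps most likely to fail**

Step 6. The C3 aryl anion may pick up a proton from the medium before it meets CBr4, fluoride or tribromomethanide may compete with bromide for the aryne, or the neighbouring phenoxy ring may capture the aryne intramolecularly. Fallback, setting out from 13 and returning at 16: 13 would be treated with CsF and I2 in MeCN, the aryne inserting into the I–I bond to give 1,2-diiodo-4-methoxy-3-phenoxybenzene F1. Heating F1 with an excess of CuBr in DMF (copper-mediated aromatic halogen exchange, which runs from iodide to bromide) should then convert both C–I bonds into C–Br bonds and deliver 16.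

Step 8. The last bromination (C2' of ring B) may lag under conditions mild enough for the free phenol, and forcing it may lead to over-bromination at C5 or C6' or to oxidation of the electron-rich bromophenol to bromodienones. Fallback, setting out from 16 and returning at 18: the bromination would be moved in front of the demethylation so that the oxygen at C1 stays masked. Compound 16 with Br2 (3 equiv) in AcOH, with FeBr3 as catalyst if the third bromination stalls, should give 1,2,5-tribromo-3-(2,4-dibromophenoxy)-4-methoxybenzene F2, the methoxy group directing to C6 as the hydroxyl does. BBr3 in CH2Cl2 would then cleave the methyl ether to give 18.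

Step 4. Metalation may occur at the wrong site (ortho to the methoxy group or on ring B next to the ether oxygen), the carbamoyl group may migrate to carbon (anionic ortho-Fries shift), or incomplete N-silylation may lead to loss of isocyanate. Fallback, setting out from 4 and returning at 13: silicon would be delivered by halogen–lithium exchange and retro-Brook migration instead of deprotonation. Compound 4 with NBS and catalytic i-Pr2NH in CH2Cl2 (ortho-selective phenol bromination, the site also being para to the methoxy group) should give 6-bromo-3-methoxy-2-phenoxyphenol F3. HMDS in THF at reflux would give (6-bromo-3-methoxy-2-phenoxyphenoxy)trimethylsilane F4. n-BuLi in THF at −100 °C would then trigger bromine–lithium exchange and a 1,3 O→C silyl shift to lithium 3-methoxy-2-phenoxy-6-(trimethylsilyl)phenoxide F5, which Tf2O would convert in the same flask into 13, bypassing 6 and 11.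

**Further compounds**
F1 | step 6 | 1,2-diiodo-4-methoxy-3-phenoxybenzene | COc1ccc(I)c(I)c1Oc1ccccc1
F2 | step 8 | 1,2,5-tribromo-3-(2,4-dibromophenoxy)-4-methoxybenzene | COc1c(Br)cc(Br)c(Br)c1Oc1ccc(Br)cc1Br
F3 | step 4 | 6-bromo-3-methoxy-2-phenoxyphenol | COc1ccc(Br)c(O)c1Oc1ccccc1
F4 | step 4 | (6-bromo-3-methoxy-2-phenoxyphenoxy)trimethylsilane | COc1ccc(Br)c(O[Si](C)(C)C)c1Oc1ccccc1
F5 | step 4 | lithium 3-methoxy-2-phenoxy-6-(trimethylsilyl)phenoxide | [Li+].COc1ccc([Si](C)(C)C)c([O-])c1Oc1ccccc1
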